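Reckon the catalyst dose of each flask before trusting its first step.

    starting material + free catalyst ⇌ catalyst intermediate A (K1 = 0.98 M⁻¹, k1 = 3180 M⁻¹ min⁻¹)
    catalyst intermediate A ⇌ catalyst intermediate B (K2 = 0.47, k2 = 796 min⁻¹)
    catalyst intermediate B → free catalyst + product (k3 = 800 min⁻¹)

in all of them: starting material 0.20 M; time 30 min

| charge | free catalyst |
|---|---|
| grey | 0.10 mM |
| amber | 0.25 mM |

- which of these there is most of at the end, counted by the starting material in it, grey (starting material / catalyst intermediate B / catalyst intermediate A / product)
- which of these there is most of at the end, counted by the starting material in it, amber (starting material / catalyst intermediate B / catalyst intermediate A / product)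
- the largest of these amounts at the end, in percent of the starting material charged, grey
- the largest of these amounts at the end, in percent of the starting material charged, amber

In grey, the first step, forward rate alone and with the charges held, gives starting material a half-life of 2.2 min, shorter than the 30 min allowed. Yet my own reckoning, with both intermediates at steady state and the catalyst counted as free, gives grey a net half-life of about 29.9 min. The two do not seem to go together.

The way back clears this up. Catalyst intermediate A falls back with constant 3240 min⁻¹, faster than its 796 min⁻¹ onward, and catalyst intermediate B returns with 1690 min⁻¹, faster than its 800 min⁻¹ to product. So a share of 0.0730 of each binding reaches product, and the effective constant is 232 M⁻¹ min⁻¹.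

Grey gets 0.696 and amber 1.74; this catalyst dose is the effective constant times the catalyst charged times the time. With the catalyst counted as free, the flask is pseudo-first-order, and the fraction left is the exponential of minus the dose: 49.9% in grey, 17.6% in amber.

The correction is the catalyst tied up in the intermediates, 0.240 per free catalyst at the start. That figure times the fraction gone is added back against the dose. Two passes give 55.4% left in grey and 21.2% in amber, which means 78.8% product there. The catalyst charge, 0.125% of the starting material even in amber, can hold hardly any of it.

The forecast gave starting material at 55.5% for grey and product at 78.8% for amber, on this ground: “Both intermediates relax within milliseconds, so I treat them as steady state.”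

The simulation gives starting material at 55.5% in grey and product at 78.8% in amber. Grey's dose of 0.696 thus stands beside a fraction 55.5% of its starting material left. Now raise grey's catalyst to 4.0 × 10⁻⁴ M, holding the time and the other charges. The dose becomes 2.78, the bare fraction left is 6.18%, and two passes of the same correction bring it to 7.71%. The simulated neighbour ends with product ahead at 92.3% of the charge and 7.71% of the starting material left.

The constants come from no measurement; the run is a simulation.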